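**Strategy.** The target's cyclopentane carries two adjacent quaternary ring carbons with cis methyls: C1 (methyl, acyl) and C2 (methyl, CH2C=O). Joining the acyl carbon to the side-chain carbonyl carbon would regenerate a cis-1,5-dimethylbicyclo[3.3.0]octane. The route therefore disconnects to a meso diquinane dione made by Weiss–Cook condensation. Biacetyl, whose two carbonyl carbons become C1 and C2, reacts with two dimethyl 3-oxoglutarates, forming four C–C bonds, both five-membered rings and the cis quaternary pair in one operation. The precursors are just these two commercial compounds. Mono-deoxygenation, chiral-base enolisation and ozonolysis then reopen one ring enantioselectively for elaboration of the two arms.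

Key step: step 1

Assumption: the sense of enantiotopic proton removal in step 4 is assigned by analogy with the parent cis-bicyclo[3.3.0]octan-3-ones, which points to the (S,S)-amide; should the enol ether prove to be the antipode, the (R,R)-amide is used with nothing else changed.

Remark: the carbinol carbons created in steps 6 and 9 are not controlled and are drawn without configuration (epimer mixtures in 14, 15, 17, 18, 20, 25–28); both become carbonyls in step 16.

**Step 1**
Reactants: 1 biacetyl; 2 dimethyl 3-oxoglutarate (2 equiv)
Product: 4 meso cis-1,5-dimethylbicyclo[3.3.0]octane-3,7-dione, via tetraester bis-enol 3 (not isolated)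
Conditions: NaHCO3, H2O (pH ca. 8.3), rt; then the slurry acidified, aq. HCl/AcOH, reflux
Reagents that add atoms: none
Why: Weiss–Cook reaction: each 3-oxoglutarate acts as a 1,3-bis-nucleophile, the first adding to biacetyl by an intermolecular aldol reaction and closing ring one by a 5-exo-trig intramolecular aldol addition to the second carbonyl; dehydration then gives a hydroxycyclopentenone, the second 3-oxoglutarate adds in Michael fashion, the remaining tertiary hydroxyl is eliminated and ring two closes by a 5-exo-trig intramolecular Michael addition, after which hot aqueous acid hydrolyses the four esters and the β-keto acids lose CO2. The closest known reaction type is the condensation of 1,2-dicarbonyl compounds with 3-oxoglutarates to cis-bicyclo[3.3.0]octane-3,7-diones, for which biacetyl is a standard substrate. The two new stereocentres are the ring-fusion carbons, and their cis relation is dictated by the strain of a trans-fused diquinane, so the tethered enolate can only bond on the face that already carries the first ring. The product is meso, so no absolute control is needed here. The selectivity required is clean 1:2 assembly over 1:1 or open-chain adducts, which the mild bicarbonate buffer and the precipitation of the tetraester bis-enol from the reversible sequence should secure.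

**Step 2**
Reactants: 4 meso cis-1,5-dimethylbicyclo[3.3.0]octane-3,7-dione
Product: 5 meso mono(2,2-dimethylpropane-1,3-diyl) ketal of 4
Conditions: 2,2-dimethylpropane-1,3-diol (1.0 equiv), p-TsOH (cat.), toluene, reflux, Dean–Stark
Reagents that add atoms: 2,2-dimethylpropane-1,3-diol, OCC(C)(C)CO
Why: Acid-catalysed ketalisation with azeotropic water removal; the two carbonyls are equivalent, so stoichiometry alone should favour the mono-ketal, with dione and bis-ketal recycled by acid equilibration, and the product stays meso.

**Step 3**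
Reactants: 5 meso mono-ketal
Product: 8 meso cis-1,5-dimethylbicyclo[3.3.0]octan-3-one, via hydrazone 6 (not isolated), via deoxygenated ketal 7 (not isolated)
Conditions: N2H4·H2O, KOH, diethylene glycol, 130 → 200 °C; then crude, 2 M HCl, THF, rt
Reagents that add atoms: water, O
Why: Wolff–Kishner reduction (Huang-Minlon variant) removes the free carbonyl under base that leaves the ketal untouched, and acid hydrolysis of the ketal then releases the remaining ketone without touching the quaternary centres.

**Step 4**
Reactants: 8 meso cis-1,5-dimethylbicyclo[3.3.0]octan-3-one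
Product: 10 (1S,5R)-1,5-dimethyl-3-(trimethylsilyloxy)bicyclo[3.3.0]oct-2-ene, via lithium enolate 9 (not isolated)
Conditions: (S,S)-bis(1-phenylethyl)amine, n-BuLi, THF, −78 °C; TMSCl, then 8, −100 °C (internal quench); Et3N, aq. NaHCO3
Reagents that add atoms: chlorotrimethylsilane, C[Si](C)(C)Cl
Why: Enantiotopic-group-selective deprotonation of a meso ketone by a C2-symmetric chiral lithium amide with internal silyl quench, a reaction type established for cis-bicyclo[3.3.0]octan-3-ones; the amide should remove the convex-face proton of one of the two mirror-related α-methylenes, which decides that the adjoining ring-fusion carbon becomes the acyl-bearing C1 and so fixes the absolute configuration of both existing quaternary centres.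

**Step 5**
Reactants: 10 (1S,5R)-silyl enol ether
Product: 12 2-[(1R,2R)-2-formyl-1,2-dimethylcyclopentyl]acetic acid, via trimethylsilyl ester 11 (not isolated)
Conditions: O3, CH2Cl2/MeOH, −78 °C; Me2S, −78 °C → rt; aq. work-up
Reagents that add atoms: ozone, [O-][O+]=O
Why: Ozonolysis of a silyl enol ether with reductive work-up cleaves the enol C=C bond to an aldehyde on C1 and a silyl ester (hydrolysed on work-up) on the CH2 arm of C2, and both stereocentres are quaternary and cannot epimerise.

**Step 6**
Reactants: 12 aldehyde acid; 13 allylmagnesium bromide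
Product: 15 (4aR,7aR)-1-allyl-4a,7a-dimethylhexahydrocyclopenta[c]pyran-3(1H)-one, via hydroxy acid 14 (not isolated)
Conditions: 13 (2.5 equiv), THF, −78 → 0 °C; 1 M HCl; then p-TsOH (cat.), toluene, 50 °C
Reagents that add atoms: none
Why: Grignard addition in which the first equivalent forms the carboxylate (opening any cyclic pseudo-acid form) and the second adds to the neopentylic aldehyde, followed by acid-catalysed δ-lactonisation made easy by the cis arms; the new carbinol centre is irrelevant because it is oxidised in step 16.

**Step 7**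
Reactants: 15 allyl lactone; 16 2-methylbut-2-ene
Product: 17 (4aR,7aR)-4a,7a-dimethyl-1-(3-methylbut-2-en-1-yl)hexahydrocyclopenta[c]pyran-3(1H)-one
Conditions: Grubbs II (3 mol %), 16/CH2Cl2, rt
Reagents that add atoms: none
Why: Olefin cross-metathesis of an unhindered terminal alkene with excess trisubstituted alkene installs the isopropylidene terminus with loss of propene, and the trisubstituted product should not re-enter the cycle.

**Step 8**
Reactants: 17 prenyl lactone
Product: 18 (4aR,7aR)-4a,7a-dimethyl-1-(3-methylbut-2-en-1-yl)octahydrocyclopenta[c]pyran-3-ol (anomer mixture)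
Conditions: DIBAL-H (1.1 equiv), CH2Cl2, −78 °C; Rochelle salt
Reagents that add atoms: none
Why: Partial hydride reduction of a δ-lactone stops at the lactol because the aluminium hemiacetal is stable at −78 °C, and the isolated alkene is inert.

**Step 9**
Reactants: 18 lactol; 19 propargyl bromide
Product: 20 1-[(1R,2R)-2-(2-hydroxypent-4-yn-1-yl)-1,2-dimethylcyclopentyl]-4-methylpent-3-en-1-ol
Conditions: Zn dust, 19 (excess), THF/sat. aq. NH4Cl, 0 °C → rt
Reagents that add atoms: none
Why: Barbier propargylation of the open hydroxy-aldehyde tautomer of the lactol, in which the allenylzinc species reacts through its γ-carbon to give the homopropargylic alcohol; the new carbinol centre is again removed in step 16.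

**Step 10**
Reactants: 21 2-hydroxy-3-methylbenzaldehyde
Product: 22 2-(tert-butyldimethylsilyloxy)-3-methylbenzaldehyde
Conditions: TBSCl, imidazole, DMF, rt
Reagents that add atoms: tert-butyldimethylsilyl chloride, CC(C)(C)[Si](C)(C)Cl
Why: Imidazole-promoted O-silylation of the phenol gives an ether that tolerates hydride, organoaluminium and palladium chemistry and is removed later by fluoride.

**Step 11**
Reactants: 22 silyl-protected aldehyde
Product: 23 [2-(tert-butyldimethylsilyloxy)-3-methylphenyl]methanol
Conditions: NaBH4, MeOH/THF, −10 → 0 °C; aq. NH4Cl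
Reagents that add atoms: none
Why: Borohydride reduction of the aldehyde, run cold and quenched promptly so that the benzylic alkoxide does not take over the silyl group from the phenolic oxygen.

**Step 12**
Reactants: 23 benzylic alcohol
Product: 24 tert-butyl[2-(chloromethyl)-6-methylphenoxy]dimethylsilane
Conditions: PPh3, NCS, CH2Cl2, 0 °C → rt
Reagents that add atoms: N-chlorosuccinimide, ClN1C(=O)CCC1=O
Why: Appel-type chlorination through the alkoxyphosphonium salt proceeds under neutral conditions that spare the aryl silyl ether.

**Step 13**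
Reactants: 20 alkynyl diol; 24 benzylic chloride
Product: 26 1-[(1R,2R)-2-[(4E)-6-[2-(tert-butyldimethylsilyloxy)-3-methylphenyl]-2-hydroxy-4-methylhex-4-en-1-yl]-1,2-dimethylcyclopentyl]-4-methylpent-3-en-1-ol, via alkenylalane 25 (not isolated)
Conditions: AlMe3 (5 equiv), Cp2ZrCl2 (0.5 equiv), CH2Cl2, 0 °C → rt; volatiles removed; then 24, Pd(PPh3)4 (5 mol %), THF, rt; Rochelle salt
Reagents that add atoms: trimethylaluminium, C[Al](C)C
Why: Zirconium-catalysed Negishi carboalumination adds methyl and aluminium syn across the terminal alkyne (methyl to the internal carbon, hydroxyls masked in situ as aluminium alkoxides) and the palladium-catalysed alkenyl–benzyl cross-coupling proceeds with retention, so the E trisubstituted alkene follows from the syn addition, with the prenyl alkene inert and room temperature chosen to avoid alkoxide-directed isomerisation of the alkenylalane.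

**Step 14**
Reactants: 26 silyl-protected arene diol
Product: 27 1-[(1R,2R)-2-[(4E)-2-hydroxy-6-(2-hydroxy-3-methylphenyl)-4-methylhex-4-en-1-yl]-1,2-dimethylcyclopentyl]-4-methylpent-3-en-1-ol
Conditions: TBAF, THF, 0 °C; aq. NH4Cl
Reagents that add atoms: none
Why: Fluoride-induced cleavage of the aryl silyl ether is done while both arms are still carbinols, so no enolisable β,γ-unsaturated ketone is exposed to the basic reagent.

**Step 15**
Reactants: 27 phenol diol
Product: 28 2-[(2E)-5-hydroxy-6-[(1R,2R)-2-(1-hydroxy-4-methylpent-3-en-1-yl)-1,2-dimethylcyclopentyl]-3-methylhex-2-en-1-yl]-6-methylcyclohexa-2,5-diene-1,4-dione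
Conditions: Fremy's salt (2.5 equiv), aq. KH2PO4, acetone/H2O, rt
Reagents that add atoms: potassium nitrosodisulfonate (Fremy's salt), [K+].[K+].[O]N(S(=O)(=O)[O-])S(=O)(=O)[O-]
Why: Teuber oxidation, in which the nitroxyl radical abstracts the phenolic hydrogen and a second equivalent oxygenates the para carbon, the only ring position able to give a quinone because both ortho positions are alkylated; alkenes and secondary alcohols are inert.

**Step 16**
Reactants: 28 quinone diol
Product: 29 2-methyl-6-[(2E)-3-methyl-6-[(1R,2R)-1,2-dimethyl-2-(4-methylpent-3-enoyl)cyclopentyl]-5-oxohex-2-en-1-yl]cyclohexa-2,5-diene-1,4-dione (target)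
Conditions: Dess–Martin periodinane (3 equiv), NaHCO3, CH2Cl2, 0 °C → rt
Reagents that add atoms: none
Why: Dess–Martin oxidation of both secondary carbinols under bicarbonate buffering should give the two β,γ-unsaturated ketones without migration of the alkenes into conjugation, erasing the uncontrolled carbinol centres while the quinone and the non-epimerisable quaternary centres are untouched.

**Compound list**

1 | biacetyl (butane-2,3-dione) | CC(=O)C(C)=O | starting material
2 | dimethyl 3-oxoglutarate | COC(=O)CC(=O)CC(=O)OC | starting material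
3 | tetramethyl cis-3,7-dihydroxy-1,5-dimethylbicyclo[3.3.0]octa-2,6-diene-2,4,6,8-tetracarboxylate (bis-enol, C4/C8 undefined) | C[C@]12C(C(=O)OC)=C(O)C(C(=O)OC)[C@@]1(C)C(C(=O)OC)=C(O)C2C(=O)OC | intermediate
4 | meso cis-1,5-dimethylbicyclo[3.3.0]octane-3,7-dione | C[C@]12CC(=O)C[C@@]1(C)CC(=O)C2 | intermediate
5 | meso cis-1,5-dimethylbicyclo[3.3.0]octane-3,7-dione mono(2,2-dimethylpropane-1,3-diyl) ketal | O=C1C[C@]2(C)CC3(C[C@]2(C)C1)OCC(C)(C)CO3 | intermediate
6 | hydrazone of 5 | NN=C1C[C@]2(C)CC3(C[C@]2(C)C1)OCC(C)(C)CO3 | intermediate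
7 | cis-1,5-dimethylbicyclo[3.3.0]octan-3-one 2,2-dimethylpropane-1,3-diyl ketal | C1C[C@]2(C)CC3(C[C@]2(C)C1)OCC(C)(C)CO3 | intermediate
8 | meso cis-1,5-dimethylbicyclo[3.3.0]octan-3-one | O=C1C[C@]2(C)CCC[C@]2(C)C1 | intermediate
9 | lithium (1S,5R)-1,5-dimethylbicyclo[3.3.0]oct-2-en-3-olate | [Li]OC1=C[C@]2(C)CCC[C@]2(C)C1 | intermediate
10 | (1S,5R)-1,5-dimethyl-3-(trimethylsilyloxy)bicyclo[3.3.0]oct-2-ene | C[Si](C)(C)OC1=C[C@]2(C)CCC[C@]2(C)C1 | intermediate
11 | trimethylsilyl 2-[(1R,2R)-2-formyl-1,2-dimethylcyclopentyl]acetate | O=C[C@]1(C)CCC[C@]1(C)CC(=O)O[Si](C)(C)C | intermediate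
12 | 2-[(1R,2R)-2-formyl-1,2-dimethylcyclopentyl]acetic acid (may sit partly as its cyclic hydroxy-lactone tautomer) | O=C[C@]1(C)CCC[C@]1(C)CC(=O)O | intermediate
13 | allylmagnesium bromide | C=CC[Mg]Br | starting material
14 | 2-[(1R,2R)-2-(1-hydroxybut-3-en-1-yl)-1,2-dimethylcyclopentyl]acetic acid | C=CCC(O)[C@]1(C)CCC[C@]1(C)CC(=O)O | intermediate
15 | (4aR,7aR)-1-allyl-4a,7a-dimethylhexahydrocyclopenta[c]pyran-3(1H)-one | C=CCC2[C@]1(C)CCC[C@]1(C)CC(=O)O2 | intermediate
16 | 2-methylbut-2-ene | CC=C(C)C | starting material
17 | (4aR,7aR)-4a,7a-dimethyl-1-(3-methylbut-2-en-1-yl)hexahydrocyclopenta[c]pyran-3(1H)-one | CC(C)=CCC2[C@]1(C)CCC[C@]1(C)CC(=O)O2 | intermediate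
18 | (4aR,7aR)-4a,7a-dimethyl-1-(3-methylbut-2-en-1-yl)octahydrocyclopenta[c]pyran-3-ol | CC(C)=CCC2[C@]1(C)CCC[C@]1(C)CC(O)O2 | intermediate
19 | propargyl bromide | C#CCBr | starting material
20 | 1-[(1R,2R)-2-(2-hydroxypent-4-yn-1-yl)-1,2-dimethylcyclopentyl]-4-methylpent-3-en-1-ol | CC(C)=CCC(O)[C@]1(C)CCC[C@]1(C)CC(O)CC#C | intermediate
21 | 2-hydroxy-3-methylbenzaldehyde | Cc1cccc(C=O)c1O | starting material
22 | 2-(tert-butyldimethylsilyloxy)-3-methylbenzaldehyde | Cc1cccc(C=O)c1O[Si](C)(C)C(C)(C)C | intermediate
23 | [2-(tert-butyldimethylsilyloxy)-3-methylphenyl]methanol | Cc1cccc(CO)c1O[Si](C)(C)C(C)(C)C | intermediate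
24 | tert-butyl[2-(chloromethyl)-6-methylphenoxy]dimethylsilane | Cc1cccc(CCl)c1O[Si](C)(C)C(C)(C)C | intermediate
25 | (E)-alkenyl(dimethyl)alane from 20, both hydroxyls as dimethylaluminium alkoxides | CC(C)=CCC(O[Al](C)C)[C@]1(C)CCC[C@]1(C)CC(O[Al](C)C)C/C(C)=C/[Al](C)C | intermediate
26 | 1-[(1R,2R)-2-[(4E)-6-[2-(tert-butyldimethylsilyloxy)-3-methylphenyl]-2-hydroxy-4-methylhex-4-en-1-yl]-1,2-dimethylcyclopentyl]-4-methylpent-3-en-1-ol | CC(C)=CCC(O)[C@]1(C)CCC[C@]1(C)CC(O)C/C(C)=C/Cc1cccc(C)c1O[Si](C)(C)C(C)(C)C | intermediate
27 | 1-[(1R,2R)-2-[(4E)-2-hydroxy-6-(2-hydroxy-3-methylphenyl)-4-methylhex-4-en-1-yl]-1,2-dimethylcyclopentyl]-4-methylpent-3-en-1-ol | CC(C)=CCC(O)[C@]1(C)CCC[C@]1(C)CC(O)C/C(C)=C/Cc1cccc(C)c1O | intermediate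
28 | 2-[(2E)-5-hydroxy-6-[(1R,2R)-2-(1-hydroxy-4-methylpent-3-en-1-yl)-1,2-dimethylcyclopentyl]-3-methylhex-2-en-1-yl]-6-methylcyclohexa-2,5-diene-1,4-dione | CC(C)=CCC(O)[C@]1(C)CCC[C@]1(C)CC(O)C/C(C)=C/CC1=CC(=O)C=C(C)C1=O | intermediate
29 | 2-methyl-6-[(2E)-3-methyl-6-[(1R,2R)-1,2-dimethyl-2-(4-methylpent-3-enoyl)cyclopentyl]-5-oxohex-2-en-1-yl]cyclohexa-2,5-diene-1,4-dione | CC(C)=CCC(=O)[C@]1(C)CCC[C@]1(C)CC(=O)C/C(C)=C/CC1=CC(=O)C=C(C)C1=O | target

**Totals.** Total step count: 16. Longest linear sequence: 13 (steps 1–9 and 13–16); steps 10–12 form the three-step arene branch.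

**Steps most likely to fail**

1. Step 4. Discrimination between the two enantiotopic α-methylenes may be weak or reversed, because both are neopentylic and flanked by the ring-fusion methyls; slow deprotonation could also let the amide be consumed by the silyl chloride. The fallback sets out from 8 and returns at 12. Ketone 8 would be enolised without asymmetric control (LDA, TMSCl, THF, −78 °C) to the racemic cis-1,5-dimethyl-3-(trimethylsilyloxy)bicyclo[3.3.0]oct-2-ene F1. This would be ozonised as in step 5 to the racemic 2-(2-formyl-1,2-dimethylcyclopentyl)acetic acid F2. Classical resolution would follow, by fractional crystallisation of the 1-phenylethylammonium salt of the (1R,2R)-acid F3 (amine enantiomer chosen so that this acid's salt crystallises). The resolving base would be confirmed by screening, and both of its antipodes are available. Acidification of the salt would release 12.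

2. Step 13. Carbometalation of the alkoxide-bearing alkyne may stall, alkene geometry may erode through alkoxide-directed isomerisation on long reaction times, or methyl rather than alkenyl may transfer in the coupling. The fallback sets out from 20 and returns at 26. The carboalumination mixture would be quenched with iodine to give the isolable (E)-alkenyl iodide diol F4, whose geometry can be checked. Chloride 24 would be converted with zinc dust and LiCl into [2-(tert-butyldimethylsilyloxy)-3-methylbenzyl]zinc chloride F5. The two would be joined by a Negishi coupling with reversed polarity (Pd(OAc)2, a dialkylbiarylphosphine ligand, slow addition of F5), conditions that tolerate free hydroxyls, to give 26.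

3. Step 16. Oxidation of the neopentylic carbinol beside the two quaternary carbons may be slow, so that the quinone degrades or the β,γ-alkenes drift into conjugation during prolonged exposure. The fallback sets out from 26 and returns at 29. The two carbinols would be oxidised first, on the robust silyl-protected arene (Dess–Martin periodinane, NaHCO3), to give the silyl-protected arene diketone F6. Acetic-acid-buffered TBAF would then free the phenol diketone F7. Fremy's salt in phosphate buffer would finally unveil the quinone as the last, near-neutral operation to give 29.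

**Further compounds**

F1 | step 4 | racemic cis-1,5-dimethyl-3-(trimethylsilyloxy)bicyclo[3.3.0]oct-2-ene (both enantiomers shown) | C[Si](C)(C)OC1=C[C@]2(C)CCC[C@]2(C)C1.C[Si](C)(C)OC1=C[C@@]2(C)CCC[C@@]2(C)C1
F2 | step 4 | racemic 2-(cis-2-formyl-1,2-dimethylcyclopentyl)acetic acid (both enantiomers shown) | O=C[C@]1(C)CCC[C@]1(C)CC(=O)O.O=C[C@@]1(C)CCC[C@@]1(C)CC(=O)O
F3 | step 4 | 1-phenylethylammonium 2-[(1R,2R)-2-formyl-1,2-dimethylcyclopentyl]acetate (single amine enantiomer, hand not drawn) | O=C[C@]1(C)CCC[C@]1(C)CC(=O)[O-].CC([NH3+])c1ccccc1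
F4 | step 13 | 1-[(1R,2R)-2-[(4E)-2-hydroxy-5-iodo-4-methylpent-4-en-1-yl]-1,2-dimethylcyclopentyl]-4-methylpent-3-en-1-ol | CC(C)=CCC(O)[C@]1(C)CCC[C@]1(C)CC(O)C/C(C)=C/I
F5 | step 13 | [2-(tert-butyldimethylsilyloxy)-3-methylbenzyl]zinc chloride | Cc1cccc(C[Zn]Cl)c1O[Si](C)(C)C(C)(C)C
F6 | step 16 | (4E)-6-[2-(tert-butyldimethylsilyloxy)-3-methylphenyl]-1-[(1R,2R)-1,2-dimethyl-2-(4-methylpent-3-enoyl)cyclopentyl]-4-methylhex-4-en-2-one | CC(C)=CCC(=O)[C@]1(C)CCC[C@]1(C)CC(=O)C/C(C)=C/Cc1cccc(C)c1O[Si](C)(C)C(C)(C)C
F7 | step 16 | (4E)-1-[(1R,2R)-1,2-dimethyl-2-(4-methylpent-3-enoyl)cyclopentyl]-6-(2-hydroxy-3-methylphenyl)-4-methylhex-4-en-2-one | CC(C)=CCC(=O)[C@]1(C)CCC[C@]1(C)CC(=O)C/C(C)=C/Cc1cccc(C)c1O
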